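## The problem

The target 33 is a 1,2-dioxolane in which both oxygen-bearing ring carbons (ring C3 and C5) are fully substituted. Each carries an ethyl group; C3 also carries an (E)-acrylic acid and C5 an (1E,4R,5E)-4-ethyl-2-methylocta-1,5-dienyl chain. The two ethyl groups lie on the same face (3S,5R). These two tertiary C–O centres are 1,3-related and tied together by the O–O bond, so their relative configuration has to come out of the ring-forming event itself and cannot be repaired afterwards. The third stereocentre (C4 of the octadienyl chain, R) lies five bonds from the ring across a trisubstituted alkene, so the ring cannot steer it and it needs reagent control. Three alkenes of defined geometry must be made, the trisubstituted one being the least forgiving. Once the O–O bond exists, dissolving metals, LiAlH4, organolithium and Grignard reagents, low-valent metals, hydrogenation and thiols are excluded, and a free hydroxyl β to a peroxide oxygen can fragment under strong base. The enabling feature is that ring C3(Et)–C4H2–C5(Et), with one sp2 carbon on each end, is the C1–C2–C3 edge of 1,3-diethylbenzene (1) together with its ortho carbons C6 and C4. If the six-membered ring is kept while the peroxide closes, arene C2 becomes a one-carbon bridge, the two C–O bonds can only be cis, and arene C5 is cut out later.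

## Retrosynthesis

**Acrylic acid last (33 ⇒ 32 ⇒ 30 + 31).** The C2=C3 bond of the acid is cut by a Wittig disconnection to aldehyde 30 and ylide 31, with ester 32 in between. The acrylate is the only Michael acceptor and the group least compatible with hydrides, so it is best introduced at the end. Aldehyde 30 has a quaternary α-carbon and cannot enolise or epimerise. It comes from silyl ether 28 through alcohol 29. The forward reaction must give E geometry without passing through a free alkoxide next to the peroxide, which a neutral stabilised ylide does.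

**Disubstituted alkene (28 ⇒ 22 + 26).** The C5=C6 bond of the octadienyl chain is cut to α-branched aldehyde 22 and propyl tetrazolyl sulfone 26. A Julia–Kocienski reaction is preferred to a Wittig reaction (Z-selective) and to metathesis (three alkenes would compete). Sulfone 26 is two steps from thiol 23, 1-bromopropane 24 and H2O2 4, via sulfide 25. The forward step must be E-selective and must not epimerise 22.

**Side-chain stereocentre (22 ⇒ 21 ⇒ 20 ⇒ 17 + 18).** The bond between the allylic CH2 and the ethyl-bearing carbon is cut to allylic bromide 17 and butanoyl oxazolidinone 18. Auxiliary control sets this remote centre independently of the ring. Joining a preformed chiral sp3 fragment by cross-coupling would put organometallics and low-valent catalysts next to the peroxide. The forward alkylation must deliver the R centre, which the (4S)-benzyl auxiliary does.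

**Trisubstituted alkene (17 ⇒ 15 ⇒ 14 ⇒ 13 ⇒ 11 + 12).** The C=C(CH3) bond is cut to aldehyde 11 and stabilised ylide 12; the ester carbon of 12 becomes the allylic CH2 of 17. A stabilised α-methyl ylide is the dependable source of an (E)-trisubstituted alkene; a secondary sulfone or non-stabilised ylide would give mixtures. In 11 the two ring arms differ (CHO against CH2OH), and the hydroxymethyl arm is silylated in 14 for the steps that follow.

**Cutting the tether (11 ⇒ 10 ⇒ 8 ⇒ 7).** In the retrosynthetic direction the two arm carbons are rejoined through one extra carbon into the three-carbon bridge of 7. Forward, HI elimination gives alkene 8, ozonolysis with borohydride work-up gives triol 10 (via ozonide 9), and periodate removes the middle carbon as formaldehyde. The arms emerge at different oxidation levels, and this matters because the core with two equal arms is meso. Dihydroxylation with double glycol cleavage would give that meso dialdehyde and is excluded for this reason.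

**Key disconnection (7 ⇒ 5 + 6).** The dioxolane O–C bond and the C–I bond are cut, leading to trans-hydroperoxy cyclohexenol 5 and N-iodosuccinimide 6. The cut removes the ring, one skeletal bond and two stereocentres. The forward reaction must favour hydroperoxide over hydroxyl attack and 5-exo over 6-endo closure.

**Hydroperoxide and arene (5 ⇒ 3 + 4; 3 ⇒ 2 ⇒ 1).** The tertiary C–OOH bond is cut to epoxide 3 and H2O2 4, with opening at the tertiary carbon under inversion. Epoxide 3 comes from desymmetrising mono-epoxidation of diene 2, the Birch product of 1. Absolute configuration therefore rests on one catalytic epoxidation of a C2v-symmetric diene.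

## Roads not taken

**Alternative 1:** The dioxolane C5–O1 bond is cut back to an acyclic precursor made by two titanium–tartrate epoxidations. In the forward key step a tertiary hydroperoxide on C3 opens a trisubstituted epoxide at its quaternary carbon with inversion (5-exo) to give A1.
- Merits: both ring stereocentres come from epoxidations of allylic alcohols, among the most dependable asymmetric reactions, and the second can raise the enantiopurity of the first. Both arms arrive oxygenated and already distinguished by a silyl ether, so no ring carbon has to be excised.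
- Weak points: the tertiary hydroperoxide must be installed at a quaternary carbon of a flexible chain, without a ring to enforce anti opening. The closure must take place at the more hindered epoxide carbon under acid, where ionisation, 6-endo attack at the secondary carbon and shifts compete. The cis relationship depends wholly on clean inversion at a tertiary centre. The sequence to the ring is longer.
- Comparison: A1 is better in enantiocontrol and in arm differentiation. The chosen plan offers a cis relationship that is a geometric necessity, and a ring reached in four steps from an arene.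

**Alternative 2:** C3–C4 and C5–O1 are cut together. SnCl4 ionises a silylperoxy ketal to a peroxycarbenium ion, the terminal CH2 of a 2-ethyl diene attacks it, and the silylperoxy oxygen captures the allyl cation at its ethyl-bearing end to give A2.
- Merits: this is the most convergent road. The whole side chain, with its stereocentre, arrives with the diene, and the total count could be roughly half that of the chosen plan.
- Weak points: the annulation is stepwise through an open allyl cation, so the cis/trans relationship of the two quaternary centres rests on a small preference between similar substituents. Facial choice at the cation rests on 1,2-induction from the acetonide. The allyl cation can be captured at its other end and can scramble the trisubstituted alkene that must be E. The diene carries two more nucleophilic alkenes, and the Lewis acid can open the acetonide.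
- Comparison: in step economy and convergence A2 is clearly better. The chosen plan offers certainty about the cis ring, an absolute configuration fixed before the side chain is attached, and alkene geometries set one at a time by controlled olefinations.

**Alternative 3:** Both C–O bonds are cut at once. Singlet oxygen adds [4+2] across diene A4 to give meso endoperoxide A3, and cleavage of its alkene releases both arms directly.
- Merits: cis is again enforced by a bicycle, both C–O bonds form in one step, and no surplus carbon exists. In steps to the cis core this road is better than the chosen one (two or three against seven).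
- Weak points: A4 is one of several isomers interconverting by 1,5-hydrogen shifts and it dimerises, so other isomers would give other peroxides. A3 is a strained 2,3-dioxabicyclo[2.2.1]heptene that rearranges near room temperature and must be handled cold. A3 is meso, so absolute configuration must come from a later desymmetrisation of two enantiotopic neopentyl arms, whose selectivity is not assured.
- Comparison: the chosen plan offers storable intermediates, an absolute configuration set by the epoxidation catalyst, and arms that leave the tether already different. It pays with three steps for cutting the tether and with enantiopurity that depends on a single epoxidation.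

Key step: step 4

Assumption: the D-fructose-derived ketone is taken to epoxidise 2 with the facial sense it shows for other 1-substituted cyclohexenes (spiro transition state); if the sense is opposite, the enantiomeric ketone is used and nothing else changes. Oxazolidinone 18 is taken as a catalogue compound.

## Route

Step 1
Reactants: 1 1,3-diethylbenzene
Product: 2 1,5-diethylcyclohexa-1,4-diene
Conditions: Li, NH3(l), EtOH, THF, −78 → −33 °C
Reagents that add atoms: none
Why: Birch reduction; protonation occurs at the unsubstituted positions 2 and 5, so both ethyl groups stay on sp2 carbons and the skipped diene is the kinetic product; no stereocentre forms.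

Step 2
Reactants: 2 1,5-diethylcyclohexa-1,4-diene
Product: 3 (1S,6R)-1,3-diethyl-7-oxabicyclo[4.1.0]hept-3-ene
Conditions: D-fructose-derived Shi ketone (1,2:4,5-di-O-isopropylidene-β-D-erythro-2,3-hexodiulo-2,6-pyranose, 30 mol %), KHSO5 (as Oxone, 0.8 equiv), K2CO3, Bu4NHSO4, aq. Na2B4O7 buffer, MeCN–CH2(OMe)2, 0 °C
Reagents that add atoms: potassium peroxymonosulfate (active component of Oxone), [K+].[O-]S(=O)(=O)OO
Why: Shi epoxidation by the chiral dioxirane; the two trisubstituted alkenes of 2 are homotopic and attack on either from the catalyst-preferred face gives the same enantiomer, so both stereocentres of 3 are set by the catalyst. The oxidant is kept substoichiometric so that bis-epoxide stays minor and unreacted 2 is recycled.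

Step 3
Reactants: 3 (1S,6R)-1,3-diethyl-7-oxabicyclo[4.1.0]hept-3-ene; 4 hydrogen peroxide
Product: 5 (1R,2R)-2,4-diethyl-2-hydroperoxycyclohex-4-en-1-ol
Conditions: H2O2 (anhydrous, in Et2O, 10 equiv), H3PMo12O40 (3 mol %), Et2O, 0 °C → rt
Reagents that add atoms: hydrogen peroxide (4), OO
Why: acid-catalysed perhydrolysis of an epoxide; H2O2 opens the activated epoxide at the tertiary carbon with inversion (anti opening) while the secondary C–O bond is untouched, giving the trans-β-hydroxy hydroperoxide. Excess anhydrous H2O2 and a weakly acidic catalyst are meant to outrun proton loss toward the arene.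

Step 4
Reactants: 5 (1R,2R)-2,4-diethyl-2-hydroperoxycyclohex-4-en-1-ol; 6 N-iodosuccinimide
Product: 7 (1R,2R,4S,5S)-1,5-diethyl-4-iodo-6,7-dioxabicyclo[3.2.1]octan-2-ol (hydroxyl and iodine both anti to the peroxide bridge)
Conditions: N-iodosuccinimide (1.2 equiv), NaHCO3, CH2Cl2, 0 °C, dark
Reagents that add atoms: N-iodosuccinimide (6), O=C1CCC(=O)N1I
Why: Iodonium transfer from 6 to the ring alkene of 5 is reversible on both faces and becomes productive when the iodonium ion sits anti to the axial hydroperoxide on C2, whose terminal oxygen then opens it at the ethyl-bearing carbon C4, forming the dioxolane O–C bond and the C–I bond in one anti addition. The closest known reaction type is the halonium-induced cyclisation of unsaturated hydroperoxides to cyclic peroxides, the peroxide counterpart of the iodolactonisation of cyclohex-3-enecarboxylic acids, which gives the same [3.2.1] bicycle. The one ring that closes, the 1,2-dioxolane, forms in a 5-exo-trig mode; the 6-endo alternative would attack the unsubstituted alkene carbon against the Markovnikov preference and give a 2,3-dioxabicyclo[2.2.2]octane. The new quaternary stereocentre C5 of 7 is controlled by C1, because a one-carbon bridge can span the ring on one face only, so the configuration set in step 3 is relayed and the two C–O bonds are necessarily cis. The new C–I stereocentre C4 is controlled by the anti course of iodonium opening and ends up trans to the peroxide bridge, axial and anti-periplanar to a C3–H bond. The selectivity needed is hydroperoxide over hydroxyl: in the reactive half-chair the trans hydroxyl on C1 is axial on the opposite face and could reach the near alkene carbon only through a four-membered ring and the far one only through a boat, whereas the more nucleophilic hydroperoxide has a strain-free 1,3-diaxial path. NaHCO3 keeps acid from acting on the β-iodo peroxide.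

Step 5
Reactants: 7 (1R,2R,4S,5S)-1,5-diethyl-4-iodo-6,7-dioxabicyclo[3.2.1]octan-2-ol
Product: 8 (1R,2R,5S)-1,5-diethyl-6,7-dioxabicyclo[3.2.1]oct-3-en-2-ol
Conditions: DBU, toluene, 60 °C
Reagents that add atoms: none
Why: E2 dehydroiodination; the axial iodide on C4 has one anti-periplanar hydrogen, on C3, and none on the bridgehead, so a single alkene forms. Both peroxide carbons are fully substituted (no Kornblum–DeLaMare path) and DBU is too weak to form the alkoxide that could fragment the β-hydroxy peroxide.

Step 6
Reactants: 8 (1R,2R,5S)-1,5-diethyl-6,7-dioxabicyclo[3.2.1]oct-3-en-2-ol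
Product: 10 (1R)-1-[(3R,5S)-3,5-diethyl-5-(hydroxymethyl)-1,2-dioxolan-3-yl]ethane-1,2-diol, via the secondary ozonide 9 (not isolated)
Conditions: O3, CH2Cl2, −78 °C; then MeOH, NaBH4, −78 → 0 °C
Reagents that add atoms: ozone, [O-][O+]=O
Why: ozonolysis with reductive borohydride work-up; the dialkyl peroxide is inert to ozone and NaBH4, the C3=C4 bond is cleaved and both ends are reduced, giving CH2OH on the former C–I side and a 1,2-diol on the other. Aprotic solvent and immediate cold reduction are chosen against the chain-shortening (anomalous) ozonolysis of allylic alcohols, which would make the arms identical.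

Step 7
Reactants: 10 (1R)-1-[(3R,5S)-3,5-diethyl-5-(hydroxymethyl)-1,2-dioxolan-3-yl]ethane-1,2-diol
Product: 11 (3R,5S)-3,5-diethyl-5-(hydroxymethyl)-1,2-dioxolane-3-carbaldehyde (expected to rest as its bicyclic lactol)
Conditions: NaIO4, THF–pH 7 buffer, 0 °C → rt
Reagents that add atoms: none
Why: periodate glycol cleavage; only the vicinal diol reacts and the middle carbon of the former bridge leaves as formaldehyde. The arms now differ in oxidation level, which keeps the core chiral, and the aldehyde has no α-hydrogen.

Step 8
Reactants: 11 (3R,5S)-3,5-diethyl-5-(hydroxymethyl)-1,2-dioxolane-3-carbaldehyde; 12 ethyl 2-(triphenyl-λ5-phosphanylidene)propanoate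
Product: 13 ethyl (2E)-3-[(3R,5S)-3,5-diethyl-5-(hydroxymethyl)-1,2-dioxolan-3-yl]-2-methylprop-2-enoate
Conditions: 12 (2 equiv), toluene, 80 °C
Reagents that add atoms: ethyl 2-(triphenyl-λ5-phosphanylidene)propanoate (12), CCOC(=O)C(C)=P(c1ccccc1)(c1ccccc1)c1ccccc1
Why: Wittig olefination with a stabilised ylide on a lactol in equilibrium with its hydroxy aldehyde; α-methyl stabilised ylides give the (E)-trisubstituted enoate, reinforced here by the quaternary aldehyde substituent. Neutral conditions avoid alkoxide formation and with it oxa-Michael closure and β-peroxy alkoxide fragmentation.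

Step 9
Reactants: 13 ethyl (2E)-3-[(3R,5S)-3,5-diethyl-5-(hydroxymethyl)-1,2-dioxolan-3-yl]-2-methylprop-2-enoate
Product: 14 ethyl (2E)-3-[(3R,5S)-5-({[tert-butyl(dimethyl)silyl]oxy}methyl)-3,5-diethyl-1,2-dioxolan-3-yl]-2-methylprop-2-enoate
Conditions: TBSCl, imidazole, DMF, rt
Reagents that add atoms: tert-butyl(chloro)dimethylsilane, CC(C)(C)[Si](C)(C)Cl
Why: silylation of a primary alcohol; it masks the hydroxyl before the hydride, enolate and carbanion steps and removes the fragmentation-prone free β-peroxy alcohol.

Step 10
Reactants: 14 ethyl (2E)-3-[(3R,5S)-5-({[tert-butyl(dimethyl)silyl]oxy}methyl)-3,5-diethyl-1,2-dioxolan-3-yl]-2-methylprop-2-enoate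
Product: 15 (2E)-3-[(3R,5S)-5-({[tert-butyl(dimethyl)silyl]oxy}methyl)-3,5-diethyl-1,2-dioxolan-3-yl]-2-methylprop-2-en-1-ol
Conditions: i-Bu2AlH, CH2Cl2, −78 °C; aq. potassium sodium tartrate
Reagents that add atoms: none
Why: 1,2-reduction of the unsaturated ester to the allylic alcohol; a dialkyl peroxide with fully substituted carbons should tolerate this hydride at −78 °C, and the alkene geometry is untouched.

Step 11
Reactants: 15 (2E)-3-[(3R,5S)-5-({[tert-butyl(dimethyl)silyl]oxy}methyl)-3,5-diethyl-1,2-dioxolan-3-yl]-2-methylprop-2-en-1-ol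
Product: 17 (3R,5S)-3-[(1E)-3-bromo-2-methylprop-1-en-1-yl]-5-({[tert-butyl(dimethyl)silyl]oxy}methyl)-3,5-diethyl-1,2-dioxolane, via the allylic methanesulfonate 16 (not isolated)
Conditions: MsCl, Et3N, CH2Cl2, −20 °C; then LiBr, THF, 0 °C → rt
Reagents that add atoms: methanesulfonyl chloride (retained only in 16), CS(=O)(=O)Cl; lithium bromide, [Li+].[Br-]
Why: mesylation followed by SN2 displacement with bromide; attack occurs at the primary CH2 because the SN2' position is shielded by the neighbouring quaternary carbon, so the (E)-geometry is kept.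

Step 12
Reactants: 17 (3R,5S)-3-[(1E)-3-bromo-2-methylprop-1-en-1-yl]-5-({[tert-butyl(dimethyl)silyl]oxy}methyl)-3,5-diethyl-1,2-dioxolane; 18 (4S)-4-benzyl-3-butanoyl-1,3-oxazolidin-2-one
Product: 20 (4S)-4-benzyl-3-{(2R,4E)-5-[(3R,5S)-5-({[tert-butyl(dimethyl)silyl]oxy}methyl)-3,5-diethyl-1,2-dioxolan-3-yl]-2-ethyl-4-methylpent-4-enoyl}-1,3-oxazolidin-2-one, via the sodium enolate 19 (not isolated)
Conditions: 18 (2 equiv), NaN(SiMe3)2, THF, −78 °C; then 17, −78 → −40 °C
Reagents that add atoms: (4S)-4-benzyl-3-butanoyl-1,3-oxazolidin-2-one (18), CCCC(=O)N1[C@@H](Cc2ccccc2)COC1=O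
Why: Evans asymmetric alkylation; the chelated sodium (Z)-enolate 19 is alkylated on the face opposite the benzyl group, which for the (4S) auxiliary gives the (2R) configuration at the new ethyl-bearing centre. The peroxide carbons carry no hydrogen and a tert-alkyl peroxide is a poor electrophile toward a hindered enolate at −78 °C.

Step 13
Reactants: 20 (4S)-4-benzyl-3-{(2R,4E)-5-[(3R,5S)-5-({[tert-butyl(dimethyl)silyl]oxy}methyl)-3,5-diethyl-1,2-dioxolan-3-yl]-2-ethyl-4-methylpent-4-enoyl}-1,3-oxazolidin-2-one
Product: 21 (2R,4E)-5-[(3R,5S)-5-({[tert-butyl(dimethyl)silyl]oxy}methyl)-3,5-diethyl-1,2-dioxolan-3-yl]-2-ethyl-4-methylpent-4-en-1-ol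
Conditions: LiBH4, MeOH (1 equiv), Et2O, 0 °C
Reagents that add atoms: none
Why: reductive removal of the oxazolidinone auxiliary; the activated imide carbonyl is reduced to the primary alcohol without epimerisation, and borohydride should not cleave the dialkyl peroxide.

Step 14
Reactants: 21 (2R,4E)-5-[(3R,5S)-5-({[tert-butyl(dimethyl)silyl]oxy}methyl)-3,5-diethyl-1,2-dioxolan-3-yl]-2-ethyl-4-methylpent-4-en-1-ol
Product: 22 (2R,4E)-5-[(3R,5S)-5-({[tert-butyl(dimethyl)silyl]oxy}methyl)-3,5-diethyl-1,2-dioxolan-3-yl]-2-ethyl-4-methylpent-4-enal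
Conditions: Dess–Martin periodinane, NaHCO3, CH2Cl2, 0 °C → rt
Reagents that add atoms: none
Why: Dess–Martin oxidation; buffered neutral conditions should give the α-branched aldehyde without epimerisation and leave peroxide, silyl ether and alkene alone; 22 is used without storage.

Step 15
Reactants: 23 1-phenyl-1H-tetrazole-5-thiol; 24 1-bromopropane
Product: 25 1-phenyl-5-(propylsulfanyl)-1H-tetrazole
Conditions: K2CO3, acetone, reflux
Reagents that add atoms: 1-bromopropane (24), CCCBr
Why: S-alkylation of the thiolate by SN2 on a primary bromide.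

Step 16
Reactants: 25 1-phenyl-5-(propylsulfanyl)-1H-tetrazole; 4 hydrogen peroxide
Product: 26 1-phenyl-5-(propane-1-sulfonyl)-1H-tetrazole
Conditions: H2O2 (30% aq.), (NH4)6Mo7O24·4H2O (cat.), EtOH, 0 °C → rt
Reagents that add atoms: hydrogen peroxide (4), OO
Why: molybdate-catalysed oxidation of the sulfide to the sulfone; the tetrazole ring is inert.

Step 17
Reactants: 22 (2R,4E)-5-[(3R,5S)-5-({[tert-butyl(dimethyl)silyl]oxy}methyl)-3,5-diethyl-1,2-dioxolan-3-yl]-2-ethyl-4-methylpent-4-enal; 26 1-phenyl-5-(propane-1-sulfonyl)-1H-tetrazole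
Product: 28 tert-butyl({(3S,5R)-3,5-diethyl-5-[(1E,4R,5E)-4-ethyl-2-methylocta-1,5-dien-1-yl]-1,2-dioxolan-3-yl}methoxy)dimethylsilane, via the potassium sulfonyl carbanion 27 (not isolated)
Conditions: 26, KN(SiMe3)2, DME, −60 °C; then 22, −60 °C → rt
Reagents that add atoms: 1-phenyl-5-(propane-1-sulfonyl)-1H-tetrazole (26), CCCS(=O)(=O)c1nnnn1-c1ccccc1
Why: Julia–Kocienski olefination; addition of 27 to the α-branched aldehyde, Smiles rearrangement and anti elimination of SO2 and tetrazolate give the (E)-disubstituted alkene, favoured by potassium in DME. The aldehyde is added to the preformed anion in the cold to protect its α-stereocentre.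

Step 18
Reactants: 28 tert-butyl({(3S,5R)-3,5-diethyl-5-[(1E,4R,5E)-4-ethyl-2-methylocta-1,5-dien-1-yl]-1,2-dioxolan-3-yl}methoxy)dimethylsilane
Product: 29 {(3S,5R)-3,5-diethyl-5-[(1E,4R,5E)-4-ethyl-2-methylocta-1,5-dien-1-yl]-1,2-dioxolan-3-yl}methanol
Conditions: Bu4NF, AcOH, THF, 0 °C → rt
Reagents that add atoms: none
Why: fluoride desilylation; AcOH keeps the liberated β-peroxy alkoxide protonated so that it cannot fragment.

Step 19
Reactants: 29 {(3S,5R)-3,5-diethyl-5-[(1E,4R,5E)-4-ethyl-2-methylocta-1,5-dien-1-yl]-1,2-dioxolan-3-yl}methanol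
Product: 30 (3S,5R)-3,5-diethyl-5-[(1E,4R,5E)-4-ethyl-2-methylocta-1,5-dien-1-yl]-1,2-dioxolane-3-carbaldehyde
Conditions: Dess–Martin periodinane, NaHCO3, CH2Cl2, 0 °C → rt
Reagents that add atoms: none
Why: Dess–Martin oxidation of a neopentyl-type primary alcohol to an aldehyde that cannot enolise.

Step 20
Reactants: 30 (3S,5R)-3,5-diethyl-5-[(1E,4R,5E)-4-ethyl-2-methylocta-1,5-dien-1-yl]-1,2-dioxolane-3-carbaldehyde; 31 ethyl 2-(triphenyl-λ5-phosphanylidene)acetate
Product: 32 ethyl (2E)-3-{(3S,5R)-3,5-diethyl-5-[(1E,4R,5E)-4-ethyl-2-methylocta-1,5-dien-1-yl]-1,2-dioxolan-3-yl}prop-2-enoate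
Conditions: 31, toluene, 60 °C
Reagents that add atoms: ethyl 2-(triphenyl-λ5-phosphanylidene)acetate (31), CCOC(=O)C=P(c1ccccc1)(c1ccccc1)c1ccccc1
Why: Wittig olefination with a stabilised ylide; a hindered non-enolisable aldehyde should give the (E)-acrylate, and the neutral concerted pathway avoids a free alkoxide β to the peroxide.

Step 21
Reactants: 32 ethyl (2E)-3-{(3S,5R)-3,5-diethyl-5-[(1E,4R,5E)-4-ethyl-2-methylocta-1,5-dien-1-yl]-1,2-dioxolan-3-yl}prop-2-enoate
Product: 33 (2E)-3-{(3S,5R)-3,5-diethyl-5-[(1E,4R,5E)-4-ethyl-2-methylocta-1,5-dien-1-yl]-1,2-dioxolan-3-yl}prop-2-enoic acid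
Conditions: LiOH, THF–H2O, rt; then dilute HCl to pH 3
Reagents that add atoms: lithium hydroxide, [Li+].[OH-]
Why: ester saponification; the peroxide carbons carry no hydrogen, so hydroxide has no Kornblum–DeLaMare pathway, and mild acidification returns the free acid.

## Compound list

1 | 1,3-diethylbenzene | CCc1cccc(CC)c1 | starting material
2 | 1,5-diethylcyclohexa-1,4-diene | CCC1=CCC=C(CC)C1 | intermediate
3 | (1S,6R)-1,3-diethyl-7-oxabicyclo[4.1.0]hept-3-ene | CCC1=CC[C@H]2O[C@@]2(CC)C1 | intermediate
4 | hydrogen peroxide | OO | starting material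
5 | (1R,2R)-2,4-diethyl-2-hydroperoxycyclohex-4-en-1-ol | O[C@@H]1CC=C(CC)C[C@@]1(CC)OO | intermediate
6 | N-iodosuccinimide | O=C1CCC(=O)N1I | starting material
7 | (1R,2R,4S,5S)-1,5-diethyl-4-iodo-6,7-dioxabicyclo[3.2.1]octan-2-ol | O[C@H]1[C@@]2(CC)C[C@]([C@@H](I)C1)(CC)OO2 | intermediate
8 | (1R,2R,5S)-1,5-diethyl-6,7-dioxabicyclo[3.2.1]oct-3-en-2-ol | O[C@H]1[C@@]2(CC)C[C@](C=C1)(CC)OO2 | intermediate
9 | secondary ozonide of 8 (1,2,4-trioxolane across former C3 and C4) | O[C@H]1[C@@]2(CC)C[C@](C3OOC1O3)(CC)OO2 | intermediate
10 | (1R)-1-[(3R,5S)-3,5-diethyl-5-(hydroxymethyl)-1,2-dioxolan-3-yl]ethane-1,2-diol | OC[C@@H](O)[C@@]1(CC)C[C@](CO)(CC)OO1 | intermediate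
11 | (3R,5S)-3,5-diethyl-5-(hydroxymethyl)-1,2-dioxolane-3-carbaldehyde (open form of the lactol 1,5-diethyl-3-oxa-6,7-dioxabicyclo[3.2.1]octan-2-ol) | O=C[C@@]1(CC)C[C@](CO)(CC)OO1 | intermediate
12 | ethyl 2-(triphenyl-λ5-phosphanylidene)propanoate | CCOC(=O)C(C)=P(c1ccccc1)(c1ccccc1)c1ccccc1 | starting material
13 | ethyl (2E)-3-[(3R,5S)-3,5-diethyl-5-(hydroxymethyl)-1,2-dioxolan-3-yl]-2-methylprop-2-enoate | CCOC(=O)/C(C)=C/[C@@]1(CC)C[C@](CO)(CC)OO1 | intermediate
14 | ethyl (2E)-3-[(3R,5S)-5-({[tert-butyl(dimethyl)silyl]oxy}methyl)-3,5-diethyl-1,2-dioxolan-3-yl]-2-methylprop-2-enoate | CCOC(=O)/C(C)=C/[C@@]1(CC)C[C@](CO[Si](C)(C)C(C)(C)C)(CC)OO1 | intermediate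
15 | (2E)-3-[(3R,5S)-5-({[tert-butyl(dimethyl)silyl]oxy}methyl)-3,5-diethyl-1,2-dioxolan-3-yl]-2-methylprop-2-en-1-ol | OC/C(C)=C/[C@@]1(CC)C[C@](CO[Si](C)(C)C(C)(C)C)(CC)OO1 | intermediate
16 | methanesulfonate of 15 | CS(=O)(=O)OC/C(C)=C/[C@@]1(CC)C[C@](CO[Si](C)(C)C(C)(C)C)(CC)OO1 | intermediate
17 | (3R,5S)-3-[(1E)-3-bromo-2-methylprop-1-en-1-yl]-5-({[tert-butyl(dimethyl)silyl]oxy}methyl)-3,5-diethyl-1,2-dioxolane | BrC/C(C)=C/[C@@]1(CC)C[C@](CO[Si](C)(C)C(C)(C)C)(CC)OO1 | intermediate
18 | (4S)-4-benzyl-3-butanoyl-1,3-oxazolidin-2-one | CCCC(=O)N1[C@@H](Cc2ccccc2)COC1=O | starting material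
19 | sodium (Z)-enolate of 18 | CC/C=C(\[O-])N1[C@@H](Cc2ccccc2)COC1=O.[Na+] | intermediate
20 | (4S)-4-benzyl-3-{(2R,4E)-5-[(3R,5S)-5-({[tert-butyl(dimethyl)silyl]oxy}methyl)-3,5-diethyl-1,2-dioxolan-3-yl]-2-ethyl-4-methylpent-4-enoyl}-1,3-oxazolidin-2-one | CC[C@H](C/C(C)=C/[C@@]1(CC)C[C@](CO[Si](C)(C)C(C)(C)C)(CC)OO1)C(=O)N2[C@@H](Cc3ccccc3)COC2=O | intermediate
21 | (2R,4E)-5-[(3R,5S)-5-({[tert-butyl(dimethyl)silyl]oxy}methyl)-3,5-diethyl-1,2-dioxolan-3-yl]-2-ethyl-4-methylpent-4-en-1-ol | CC[C@H](C/C(C)=C/[C@@]1(CC)C[C@](CO[Si](C)(C)C(C)(C)C)(CC)OO1)CO | intermediate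
22 | (2R,4E)-5-[(3R,5S)-5-({[tert-butyl(dimethyl)silyl]oxy}methyl)-3,5-diethyl-1,2-dioxolan-3-yl]-2-ethyl-4-methylpent-4-enal | CC[C@H](C/C(C)=C/[C@@]1(CC)C[C@](CO[Si](C)(C)C(C)(C)C)(CC)OO1)C=O | intermediate
23 | 1-phenyl-1H-tetrazole-5-thiol | Sc1nnnn1-c1ccccc1 | starting material
24 | 1-bromopropane | CCCBr | starting material
25 | 1-phenyl-5-(propylsulfanyl)-1H-tetrazole | CCCSc1nnnn1-c1ccccc1 | intermediate
26 | 1-phenyl-5-(propane-1-sulfonyl)-1H-tetrazole | CCCS(=O)(=O)c1nnnn1-c1ccccc1 | intermediate
27 | potassium α-sulfonyl carbanion of 26 | CC[CH-]S(=O)(=O)c1nnnn1-c1ccccc1.[K+] | intermediate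
28 | tert-butyl({(3S,5R)-3,5-diethyl-5-[(1E,4R,5E)-4-ethyl-2-methylocta-1,5-dien-1-yl]-1,2-dioxolan-3-yl}methoxy)dimethylsilane | CC/C=C/[C@H](CC)C/C(C)=C/[C@@]1(CC)C[C@](CO[Si](C)(C)C(C)(C)C)(CC)OO1 | intermediate
29 | {(3S,5R)-3,5-diethyl-5-[(1E,4R,5E)-4-ethyl-2-methylocta-1,5-dien-1-yl]-1,2-dioxolan-3-yl}methanol | CC/C=C/[C@H](CC)C/C(C)=C/[C@@]1(CC)C[C@](CO)(CC)OO1 | intermediate
30 | (3S,5R)-3,5-diethyl-5-[(1E,4R,5E)-4-ethyl-2-methylocta-1,5-dien-1-yl]-1,2-dioxolane-3-carbaldehyde | CC/C=C/[C@H](CC)C/C(C)=C/[C@@]1(CC)C[C@](C=O)(CC)OO1 | intermediate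
31 | ethyl 2-(triphenyl-λ5-phosphanylidene)acetate | CCOC(=O)C=P(c1ccccc1)(c1ccccc1)c1ccccc1 | starting material
32 | ethyl (2E)-3-{(3S,5R)-3,5-diethyl-5-[(1E,4R,5E)-4-ethyl-2-methylocta-1,5-dien-1-yl]-1,2-dioxolan-3-yl}prop-2-enoate | CC/C=C/[C@H](CC)C/C(C)=C/[C@@]1(CC)C[C@](/C=C/C(=O)OCC)(CC)OO1 | intermediate
33 | (2E)-3-{(3S,5R)-3,5-diethyl-5-[(1E,4R,5E)-4-ethyl-2-methylocta-1,5-dien-1-yl]-1,2-dioxolan-3-yl}prop-2-enoic acid | CC/C=C/[C@H](CC)C/C(C)=C/[C@@]1(CC)C[C@](/C=C/C(=O)O)(CC)OO1 | target

## Step count and least certain steps

Total step count: 21. Longest linear sequence: 19 steps (steps 1–14 and 17–21); steps 15 and 16 prepare sulfone 26.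

**Step 4 (key step).** The most likely failure is participation of the C1 hydroxyl in opening the iodonium ion (transannular ether formation through a boat conformer), or 6-endo closure. The fallback removes the competing nucleophile instead of trying to outrun it. It sets out from 5: Et3SiOTf and 2,6-lutidine give the bis(triethylsilyl) derivative F1. K2CO3 in MeOH at 0 °C methanolyses only the silyl peroxide, the peroxide anion being the better leaving group, to give the hydroperoxy silyl ether F2. N-iodosuccinimide then closes F2 to the silylated iodo peroxide F3, and HF·pyridine returns the route at 7.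

**Step 2.** The likely failure is incomplete facial discrimination by the ketone catalyst on a small alkyl-substituted cyclohexadiene, together with over-oxidation, which would leave scalemic material. The fallback is a classical resolution at the first rigid secondary carbinol. It sets out from 8: esterification with (2S)-2-methoxy-2-phenylacetic acid (DCC, DMAP) gives the O-methylmandelate F4. The diastereomers are separated by chromatography or crystallisation, and K2CO3 in MeOH returns the route at enantiopure 8. Racemic 3 from a peracid epoxidation of 2 could be carried through steps 3 to 5 and resolved the same way.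

**Step 3.** The likely failure is ionisation at the tertiary carbon outrunning capture by the weak nucleophile, followed by proton loss, dehydration and re-aromatisation, or hydrolysis by adventitious water. The fallback separates opening from peroxide delivery. It sets out from 3: aqueous HBr in CH2Cl2 at −40 °C should give the trans-bromohydrin F5, bromide being a fast trap. AgOSO2CF3 with excess anhydrous H2O2 in Et2O at −20 °C then effects a silver-assisted perhydrolysis, in which the trans hydroxyl assists loss of bromide and H2O2 enters anti to it. The route is rejoined at 5. This fallback still passes through a cationic species, but without the polyoxometalate acid and at lower temperature.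

**Step 6.** The likely failure is anomalous ozonolysis, in which the hydroxy-substituted carbonyl oxide fragments and the diol arm is shortened before reduction. Both arms would then become CH2OH, and the core would be meso. The fallback sets out from 8: TBSOTf and 2,6-lutidine give the silyl ether F6, ozonolysis with NaBH4 work-up gives the mono-silylated triol F7, and HF·pyridine returns the route at 10.

**Step 8.** The likely failure is sluggish olefination, because little open hydroxy aldehyde is present beside the bicyclic lactol and the carbonyl is neopentyl-like. On forcing, the free hydroxyl could add to the new enoate. The fallback separates the arms by protection before the aldehyde is released. It sets out from 10: 2,2-dimethoxypropane and PPTS give the acetonide alcohol F8, and TBSCl with imidazole gives its silyl ether F9. Aqueous AcOH in THF frees the silyl-protected diol F10, and NaIO4 gives the silyloxy aldehyde F11, which cannot form a lactol. A Wittig reaction of F11 with 12 returns the route at 14.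

## Further compounds

F1 | step 4 | triethyl{[(1R,2R)-2,4-diethyl-2-(triethylsilylperoxy)cyclohex-4-en-1-yl]oxy}silane | CC[Si](CC)(CC)O[C@@H]1CC=C(CC)C[C@@]1(CC)OO[Si](CC)(CC)CC
F2 | step 4 | {[(1R,2R)-2,4-diethyl-2-hydroperoxycyclohex-4-en-1-yl]oxy}triethylsilane | CC[Si](CC)(CC)O[C@@H]1CC=C(CC)C[C@@]1(CC)OO
F3 | step 4 | {[(1R,2R,4S,5S)-1,5-diethyl-4-iodo-6,7-dioxabicyclo[3.2.1]octan-2-yl]oxy}triethylsilane | CC[Si](CC)(CC)O[C@H]1[C@@]2(CC)C[C@]([C@@H](I)C1)(CC)OO2
F4 | step 2 | (1R,2R,5S)-1,5-diethyl-6,7-dioxabicyclo[3.2.1]oct-3-en-2-yl (2S)-2-methoxy-2-phenylacetate | CO[C@H](C(=O)O[C@H]1[C@@]2(CC)C[C@](C=C1)(CC)OO2)c3ccccc3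
F5 | step 3 | (1R,2R)-2-bromo-2,4-diethylcyclohex-4-en-1-ol | O[C@@H]1CC=C(CC)C[C@@]1(CC)Br
F6 | step 6 | tert-butyl{[(1R,2R,5S)-1,5-diethyl-6,7-dioxabicyclo[3.2.1]oct-3-en-2-yl]oxy}dimethylsilane | CC(C)(C)[Si](C)(C)O[C@H]1[C@@]2(CC)C[C@](C=C1)(CC)OO2
F7 | step 6 | (2R)-2-{[tert-butyl(dimethyl)silyl]oxy}-2-[(3R,5S)-3,5-diethyl-5-(hydroxymethyl)-1,2-dioxolan-3-yl]ethan-1-ol | OC[C@@H](O[Si](C)(C)C(C)(C)C)[C@@]1(CC)C[C@](CO)(CC)OO1
F8 | step 8 | {(3S,5R)-5-[(4R)-2,2-dimethyl-1,3-dioxolan-4-yl]-3,5-diethyl-1,2-dioxolan-3-yl}methanol | CC1(C)OC[C@@H](O1)[C@@]2(CC)C[C@](CO)(CC)OO2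
F9 | step 8 | tert-butyl({(3S,5R)-5-[(4R)-2,2-dimethyl-1,3-dioxolan-4-yl]-3,5-diethyl-1,2-dioxolan-3-yl}methoxy)dimethylsilane | CC1(C)OC[C@@H](O1)[C@@]2(CC)C[C@](CO[Si](C)(C)C(C)(C)C)(CC)OO2
F10 | step 8 | (1R)-1-[(3R,5S)-5-({[tert-butyl(dimethyl)silyl]oxy}methyl)-3,5-diethyl-1,2-dioxolan-3-yl]ethane-1,2-diol | OC[C@@H](O)[C@@]1(CC)C[C@](CO[Si](C)(C)C(C)(C)C)(CC)OO1
F11 | step 8 | (3R,5S)-5-({[tert-butyl(dimethyl)silyl]oxy}methyl)-3,5-diethyl-1,2-dioxolane-3-carbaldehyde | O=C[C@@]1(CC)C[C@](CO[Si](C)(C)C(C)(C)C)(CC)OO1
A1 | alternative 1 | (3S,5R)-3,5-diethyl-1,2-dioxolane with (1S)-1,2-dihydroxyethyl on C5 and (1R)-2-(tert-butyldiphenylsilyloxy)-1-hydroxyethyl on C3 | OC[C@H](O)[C@@]1(CC)C[C@]([C@H](O)CO[Si](C(C)(C)C)(c2ccccc2)c2ccccc2)(CC)OO1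
A2 | alternative 2 | (3S,5R)-3-[(4R)-2,2-dimethyl-1,3-dioxolan-4-yl]-3,5-diethyl-5-[(1E,4R,5E)-4-ethyl-2-methylocta-1,5-dien-1-yl]-1,2-dioxolane | CC/C=C/[C@H](CC)C/C(C)=C/[C@@]1(CC)C[C@]([C@H]2COC(C)(C)O2)(CC)OO1
A3 | alternative 3 | (1R,4S)-1,4-diethyl-2,3-dioxabicyclo[2.2.1]hept-5-ene (meso) | CC[C@@]12OO[C@@](CC)(C=C1)C2
A4 | alternative 3 | 1,4-diethylcyclopenta-1,3-diene | CCC1=CC=C(CC)C1
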